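Substrate is the molecule we follow, and in the south run it leaves at two different paces.

| flask | substrate | partner | second reagent | remark | time |
|---|---|---|---|---|---|
| north-west | 0.20 M | 0.26 M | 0.40 M | run made earlier |  |
| west | 0.13 M | 0.26 M | 0.40 M | run made earlier |  |
| south | 0.30 M | 0.26 M | 0.40 M | run made earlier |  |
| Saturday's | 0.20 M | 0.260 M | 0.400 M | everything together in a closed stirred flask, run for 3.0 h | 3.0 h |
| Thursday's | 0.20 M | 0.260 M (fed, over 2.40 h) | 0.400 M | all but partner at the start; partner goes in evenly over 2.40 h, the run ends at 3.0 h | 3.0 h |
| Wednesday's | 0.20 M | 0.260 M | 0.400 M | one stirred flow tank at steady state, fed with the mixture as stated, mean residence time 15.0 h |  |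
| Monday's | 0.20 M | 0.260 M | 0.400 M | a single well-mixed tank run continuously and read at steady state, 3.0 h in it on average |  |

- north-west (time / min: target / %, substrate / %): 8.00: 0, 92.4; 20.0: 0, 80.5; 50.0: 1.3, 65.3; 120: 6.2, 43.4
- west (time / h: target / %, substrate / %): 0.250: 0, 86.0; 0.667: 1.8, 69.0; 1.50: 5.3, 49.4; 4.00: 15.0, 21.2
- south (time / h: target / %, substrate / %): 0.417: 0.7, 78.2; 1.33: 1.8, 54.5; 2.50: 8.9, 38.9; 4.00: 12.2, 28.1

(standard deviation of a reading: 1 percentage point)

* the set-up with the highest amount of target at the outlet or at the end, in percent of the substrate put in ("none" if the first two lie within 2 percentage points) (Saturday's / Thursday's / Wednesday's / Monday's / none)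
* amount of target at the outlet or at the end, in percent of the substrate put in, Saturday's
* amount of target at the outlet or at the end, in percent of the substrate put in, Thursday's
* amount of target at the outlet or at the end, in percent of the substrate put in, Wednesday's
* amount of target at the outlet or at the end, in percent of the substrate put in, Monday's

- the stated concentrations are those of everything mixed, before any reaction; amounts are the same in each set-up
- the feed brings no volume worth counting
- the earlier runs were made in a closed, stirred flask

Up to the first south reading at 0.417 h, substrate has lost 0.0654 M against a partner charge of 0.26 M. We therefore treat partner as roughly at its charge and read a pseudo-first-order mean life from the loss of substrate: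

t_go = 1.70 h

Between the last two south readings, the loss gives a longer mean life:

t_late = 4.61 h

If each substrate lost took one partner, c(partner) at 2.50 h would be 0.0767 M. A pace proportional to c(partner) would then be about 0.174 h⁻¹, which is slower than the 0.217 h⁻¹ read late. As an estimate from readings that scatter by 1 percentage point, we therefore take t_late as the mean life by a way out that needs no partner, though some partner route may remain in that reading. On this estimate, the share leaving through partner is:

(t_late − t_go)/t_late = 63.2%

We call this the partner chance: the selectivity at this fork, read from the south run, for a molecule of substrate with partner roughly at its charge.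

The forecast gives 10.5% for Saturday's, 5.5% for Thursday's, 44% for Wednesday's and 11% for Monday's, so Wednesday's comes out best. Of Wednesday's it says: “This is an extrapolation, since any slow loss of target is unseen.” Our own reckoning for Wednesday's differs: the forecast's figure times the partner chance gives 27.8%.

The flask gives 10.9% for Saturday's, 4.88% for Thursday's, 18.1% for Wednesday's and 8.31% for Monday's, so Wednesday's is best.

    substrate + second reagent → side product (k = 1.60 × 10⁻⁴ L mol⁻¹ s⁻¹)
    second reagent + intermediate → target (k = 1.50 × 10⁻⁴ L mol⁻¹ s⁻¹)
    partner ⇌ dormant form (K = 1.60, k = 6.70 × 10⁻⁵ s⁻¹)
    partner → decomposed reagent (k = 2.90 × 10⁻⁵ s⁻¹)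
    substrate + partner → intermediate (k = 3.90 × 10⁻⁴ L mol⁻¹ s⁻¹)

Wednesday's 18.1% lies below our 27.8% and below the forecast's 44%. At Saturday's charge, the half-life of substrate by the partner path alone is 1.9 h, shorter than the 3.0 h by the side-product path alone. Thursday's flask, left ten times as long, reaches 35.1% at 30.0 h, below the partner chance of 63.2%.

The earlier runs and the new flask stem from a simulated flask with constants of no real substance, and the scatter is random.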